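**Remark on the chemistry:** the SMILES is read as (S) at C3 (priorities C4 > C2 > C1' > H). The C4 configuration of the intermediates is immaterial for the target, because C4 ends as a ketone.

## Analysis of the target

Target 25 is an isoflavanone. Ring A (C4a, C5–C8, C8a) is fused through C4a–C8a to the dihydropyranone ring C (O1, C2, C3, C4), and ring B sits on C3. C3 is the only stereocentre, so nothing in the molecule can relay or correct its configuration. C3–H is benzylic and α to the aryl ketone C4, so the centre racemises through the enol under base and, more slowly, under acid. Each aromatic ring carries a free phenol ortho to a 3-methylbut-2-enyl (prenyl) group (O7/C6 and O4'/C3'). Acid closes such pairs to 2,2-dimethylchromans, and hydrogenation or electrophilic oxidants attack the trisubstituted alkenes. The classical difficulty is ring A, since prenylation of a resorcinol-type ring does not distinguish C6 from C8 cleanly. The strategy reads ring A as three two-carbon units: C8a(–O1)/C8, C7(–O)/C6(–prenyl) and C4a(–C4)/C5. These are an ethynyl ether, a siloxyalkyne and a propargylic alkyne, so every substituent of ring A is fixed by an alkyne terminus and ring C arises from the tether O1–C2–C3–C4.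

## Retrosynthetic reasoning

**25 ⇒ 24 ⇒ 23 ⇒ 22 (no skeletal bond cut).** The end of the route is arranged so that C3 sits next to a carbonyl group as late and as briefly as possible. The phenols of 25 come from the bis(triisopropylsilyl) ether 24 by buffered fluoride, the one deprotection that tolerates both the prenyl groups and an α-aryl ketone. The ketone of 24 is traced to the C4 alcohol 23, and 23 to the triethylsilyl ether 22. An alkyl triethylsilyl ether is far more labile to mild acid than aryl triisopropylsilyl ethers, which lets O4 be freed alone.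

**22 ⇒ 18 + 21 (C4a–C8a, C5–C6, C7–C8).** Ring A is cut across three bonds at once, which opens ring C as well. Cutting here, and not at C6–prenyl or at an aryl–oxygen bond, removes the C6/C8 regiochemical problem altogether. It also makes the route convergent and keeps C3 in a compound without any carbonyl group. The forward reaction must join diyne 18 and siloxyalkyne 21 in a cross (2+2+2) cycloaddition with head-to-tail orientation of the two oxygen-bearing alkynes. This is the step that carries the risk, so everything before it is kept to well-established chemistry.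

**21 ⇒ 19 (via 20).** The siloxyalkyne is cut at O–Si and at the alkyne carbon bearing the side chain. Ester 19 already holds the prenyl-type chain; one-carbon homologation to ynolate 20 and O-silylation with a bulky silyl group give 21 in one flask.

**18 ⇒ 17 ⇒ 15 ⇒ 14 ⇒ 13 (ethynyl ether).**
- The two carbons C8a and C8 are placed on the primary oxygen of alcohol 13 through formate 14 (C8a), the dichlorovinyl ether 15 (C8) and elimination to acetylide 16, protonated to 17.
- The more direct alkoxide addition to a chlorinated alkene was set aside. A metal alkoxide at O1 sits 1,5 to the triethylsilyl ether at O4 and would invite O→O silyl migration, and with it etherification of the wrong oxygen. The formate sequence never generates that alkoxide.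
- The trimethylsilyl group on the C4a/C5 alkyne is kept through the alkyllithium step and removed last (17 ⇒ 18).
- Ring B carries a triisopropylsilyl ether because a less hindered aryl silyl ether would not survive this basic alcoholysis.

**13 ⇒ 12 ⇒ 11 ⇒ 8 + 9 (C3–C4, via 10).** Cutting C3–C4 in the aldol sense gives the arylacetyl imide 8 and ynal 9. One syn-aldol reaction creates C3 and brings in C4, C4a and C5. Auxiliary 6 must be the (R) enantiomer: the acyl carbon becomes C2, and the aldol then gives 2R in 11, which is 3S in the chroman numbering once the acyl carbon is reduced. Silylation (12) and reductive removal of the auxiliary (13) follow.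

**8 ⇒ 5 + 6 (via 7); 5 ⇒ 4 ⇒ 2 + 3; 2 ⇒ 1.** The imide comes from acid 5 and auxiliary 6 through the mixed anhydride 7. The C3'–prenyl bond of ester 4 is cut to aryl bromide 2 and prenylstannane 3. This places the prenyl group by the position of a halogen in commercial 1 and not by electrophilic substitution.

## Alternatives that were turned down

**Alternative 1:** Ring A alone is disconnected, at C7–C8, C4a–C8a and C6–C7, into a vinylketene and an alkoxyalkyne.
- Forward key step: irradiation of diazo ketone A2 triggers a Wolff rearrangement. The vinylketene adds methoxyethyne A3 in a (2+2) cycloaddition, and the 4-vinylcyclobutenone opens and recloses (4π then 6π electrocyclisation) to phenol A1.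
- For: A1 has the prenyl group, a free hydroxyl (future O7) and a methyl ether (future O1) exactly where ring A needs them. The regiochemistry follows from the mechanism, and the benzannulation is an established reaction type. On precedent this alternative is clearly stronger than the chosen route.
- Against: A1 is only ring A, with C4a still a C–H. Acylation at C4a, closure of ring C and an asymmetric step that creates C3 next to the ketone are all still to come. The methyl ether at O1 must be cleaved by a Lewis acid in a molecule whose prenyl group sits ortho to a phenol, which is the arrangement that cyclises to a chroman.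
- Comparison: the chosen strategy gives up proven regiocontrol. In return it makes rings A and C in one step, with C3 already set and not epimerisable, and needs far fewer operations after ring A exists.

**Alternative 2:** The C3–C4 bond is disconnected to an acyl anion equivalent at C4 and an electrophilic C3.
- Forward key step: a chiral triazolium-derived carbene with a weak amine base converts aldehyde A5 into its Breslow intermediate. Loss of acetate unmasks a ring B quinone methide, and 1,6-addition to its exocyclic carbon forms C3–C4, closes ring C and restores ring B as the phenol, giving A4.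
- For: C3 is set catalytically from an achiral precursor, and A4 is one deprotection from the target. Intramolecular Stetter closures of salicylaldehyde ethers to chroman-4-ones are well known. In step count after the key step this alternative is stronger.
- Against: the new centre is born α to the ketone in a basic medium, so its configuration can erode as it forms. The quinone methide has hydrogens on C2 and can tautomerise to a hydroxystyrene enol ether. Face selection on a transient acyclic acceptor of uncertain geometry is not assured. A5 also needs a ring A salicylaldehyde that already carries the C6 prenyl group, so the C6/C8 problem is only moved into a starting material.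
- Comparison: the chosen route sets C3 with a stoichiometric auxiliary, which is less elegant but dependable, keeps it away from any carbonyl until the last two steps, and solves the ring A pattern by construction.

**Alternative 3:** Ring B is disconnected at C1'–C6' and C2'–C3'.
- Forward key step: a secondary amine with a carboxylic acid co-catalyst turns aldehyde A8 into its enamine, which adds to ynone A7 (C1'–C6'). Intramolecular aldol condensation then forms C2'–C3', and the ring tautomerises to the phenol of A6.
- For: the step is metal-free, fixes the 3'-prenyl-4'-hydroxy pattern without any aryl prenylation, and does not endanger C3, which is not α to a carbonyl in A8. On mildness and operational simplicity it is at least equal to the chosen key step.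
- Against: it builds the one ring that is easy to obtain. A prenylated 4-hydroxyphenylacetic acid is one cross-coupling from a commercial bromophenol. The hard parts, namely ring A with its C6 prenyl group, ring C and both stereocentres, are all left in A8, which is itself a multistep chiral target. A6 also has a free phenol beside two silyl ethers, so reprotection would be needed before C4 is oxidised.
- Comparison: the chosen strategy spends its key step on ring A, where the real difficulty of the target lies.

Key step: step 13

## Route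

**Step 1**
Reactants: 1 methyl 2-(3-bromo-4-hydroxyphenyl)acetate
Product: 2 methyl 2-[3-bromo-4-(triisopropylsilyloxy)phenyl]acetate
Conditions: TIPSCl, imidazole, DMF, rt
Reagents that add atoms: chlorotriisopropylsilane, CC(C)[Si](Cl)(C(C)C)C(C)C
Why: Silylation of a phenol with a silyl chloride and imidazole; the triisopropylsilyl ether is chosen because it has to survive aqueous hydroxide, an alkyllithium and carbonate in methanol later on.

**Step 2**
Reactants: 2 methyl 2-[3-bromo-4-(triisopropylsilyloxy)phenyl]acetate; 3 tributyl(3-methylbut-2-enyl)stannane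
Product: 4 methyl 2-[3-(3-methylbut-2-enyl)-4-(triisopropylsilyloxy)phenyl]acetate
Conditions: Pd(PPh3)4 (5 mol%), DMF, 100 °C
Reagents that add atoms: none
Why: Stille coupling; after oxidative addition of zerovalent palladium to the C–Br bond and transmetalation, the η3-prenyl(aryl)palladium intermediate should reductively eliminate at its unsubstituted CH2 terminus and give the linear prenyl arene. The neutral medium spares the methyl ester and the aryl silyl ether.

**Step 3**
Reactants: 4 methyl 2-[3-(3-methylbut-2-enyl)-4-(triisopropylsilyloxy)phenyl]acetate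
Product: 5 2-[3-(3-methylbut-2-enyl)-4-(triisopropylsilyloxy)phenyl]acetic acid
Conditions: LiOH·H2O, THF/MeOH/H2O, 0 °C → rt; then 1 M HCl to pH 4, 0 °C
Reagents that add atoms: lithium hydroxide, [Li+].[OH-]
Why: Saponification of an unhindered methyl arylacetate, which is fast at 0 °C; the aryl triisopropylsilyl ether, shielded by the ortho prenyl group, should outlast the short exposure, and the cold, brief acidification cannot cyclise the prenyl group because the neighbouring phenol is masked.

**Step 4**
Reactants: 5 2-[3-(3-methylbut-2-enyl)-4-(triisopropylsilyloxy)phenyl]acetic acid; 6 (R)-4-benzyloxazolidin-2-one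
Product: 8 (4R)-4-benzyl-3-{2-[3-(3-methylbut-2-enyl)-4-(triisopropylsilyloxy)phenyl]acetyl}-1,3-oxazolidin-2-one, via mixed pivalic anhydride 7 (not isolated)
Conditions: PivCl, Et3N, THF, −20 °C; then LiCl, 6, −20 °C → rt
Reagents that add atoms: none
Why: N-Acylation of an oxazolidinone through a mixed anhydride; the hindered pivaloyl carbonyl directs the LiCl-activated oxazolidinone to the arylacetyl carbonyl, and no strong base is present that could enolise the arylacetyl unit.

**Step 5**
Reactants: 8 (4R)-4-benzyl-3-{2-[3-(3-methylbut-2-enyl)-4-(triisopropylsilyloxy)phenyl]acetyl}-1,3-oxazolidin-2-one; 9 3-(trimethylsilyl)propynal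
Product: 11 (4R)-4-benzyl-3-{(2R,3R)-3-hydroxy-2-[3-(3-methylbut-2-enyl)-4-(triisopropylsilyloxy)phenyl]-5-(trimethylsilyl)pent-4-ynoyl}-1,3-oxazolidin-2-one, via dibutylboron Z-enolate 10 (not isolated)
Conditions: Bu2BOTf, i-Pr2NEt, CH2Cl2, 0 °C; then 9, −78 → 0 °C; then pH 7 buffer, MeOH, H2O2, 0 °C
Reagents that add atoms: none
Why: Evans syn-aldol reaction; soft enolisation gives Z-enolate 10, which reacts through a closed Zimmerman–Traxler chair with the oxazolidinone carbonyl turned away from the enolate oxygen, so the aldehyde adds to the enolate face remote from the benzyl group of the (R)-auxiliary. This sets C3 (2R in 11, 3S in the chroman numbering) and the syn carbinol C4 (3R in 11). The silylated ynal is non-enolisable and reactive, which limits retro-aldol and epimerisation of the acidic α-aryl centre.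

**Step 6**
Reactants: 11 (4R)-4-benzyl-3-{(2R,3R)-3-hydroxy-2-[3-(3-methylbut-2-enyl)-4-(triisopropylsilyloxy)phenyl]-5-(trimethylsilyl)pent-4-ynoyl}-1,3-oxazolidin-2-one
Product: 12 (4R)-4-benzyl-3-{(2R,3R)-2-[3-(3-methylbut-2-enyl)-4-(triisopropylsilyloxy)phenyl]-3-(triethylsilyloxy)-5-(trimethylsilyl)pent-4-ynoyl}-1,3-oxazolidin-2-one
Conditions: TESOTf, 2,6-lutidine, CH2Cl2, −78 → 0 °C
Reagents that add atoms: triethylsilyl trifluoromethanesulfonate, CC[Si](CC)(CC)OS(=O)(=O)C(F)(F)F
Why: Silylation of a secondary alcohol with a silyl triflate and a hindered pyridine base, which is too weak to start a retro-aldol reaction or to enolise the imide.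

**Step 7**
Reactants: 12 (4R)-4-benzyl-3-{(2R,3R)-2-[3-(3-methylbut-2-enyl)-4-(triisopropylsilyloxy)phenyl]-3-(triethylsilyloxy)-5-(trimethylsilyl)pent-4-ynoyl}-1,3-oxazolidin-2-one
Product: 13 (2S,3R)-2-[3-(3-methylbut-2-enyl)-4-(triisopropylsilyloxy)phenyl]-3-(triethylsilyloxy)-5-(trimethylsilyl)pent-4-yn-1-ol
Conditions: LiBH4, MeOH (1 equiv), THF, 0 °C
Reagents that add atoms: none
Why: Reductive cleavage of an N-acyl oxazolidinone at the exocyclic carbonyl by LiBH4, giving the primary alcohol and releasing the auxiliary; silyl ethers and the silylalkyne are inert to borohydride. From here on C3 is no longer α to a carbonyl group and cannot epimerise.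

**Step 8**
Reactants: 13 (2S,3R)-2-[3-(3-methylbut-2-enyl)-4-(triisopropylsilyloxy)phenyl]-3-(triethylsilyloxy)-5-(trimethylsilyl)pent-4-yn-1-ol
Product: 14 (2S,3R)-2-[3-(3-methylbut-2-enyl)-4-(triisopropylsilyloxy)phenyl]-3-(triethylsilyloxy)-5-(trimethylsilyl)pent-4-ynyl formate
Conditions: acetic formic anhydride (preformed), pyridine, CH2Cl2, 0 °C
Reagents that add atoms: acetic formic anhydride, CC(=O)OC=O
Why: O-Formylation by a mixed anhydride, whose formyl carbonyl is the more electrophilic; no alkoxide is generated, so the triethylsilyl group cannot migrate from O4 to the primary oxygen.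

**Step 9**
Reactants: 14 (2S,3R)-2-[3-(3-methylbut-2-enyl)-4-(triisopropylsilyloxy)phenyl]-3-(triethylsilyloxy)-5-(trimethylsilyl)pent-4-ynyl formate
Product: 15 (2S,3R)-1-(2,2-dichloroethenyloxy)-2-[3-(3-methylbut-2-enyl)-4-(triisopropylsilyloxy)phenyl]-3-(triethylsilyloxy)-5-(trimethylsilyl)pent-4-yne
Conditions: PPh3, CCl4, THF, 60 °C
Reagents that add atoms: tetrachloromethane, ClC(Cl)(Cl)Cl
Why: Wittig-type dichloromethylenation of a formate ester by the ylide formed from PPh3 and CCl4, the ester counterpart of the first stage of a Corey–Fuchs sequence; formates are the esters electrophilic enough for it, and the medium is neutral.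

**Step 10**
Reactants: 15 (2S,3R)-1-(2,2-dichloroethenyloxy)-2-[3-(3-methylbut-2-enyl)-4-(triisopropylsilyloxy)phenyl]-3-(triethylsilyloxy)-5-(trimethylsilyl)pent-4-yne
Product: 17 (2S,3R)-1-(ethynyloxy)-2-[3-(3-methylbut-2-enyl)-4-(triisopropylsilyloxy)phenyl]-3-(triethylsilyloxy)-5-(trimethylsilyl)pent-4-yne, via lithium alkynyl ether 16 (not isolated)
Conditions: n-BuLi (2.2 equiv), THF, −78 → −40 °C; then MeOH, −78 °C
Reagents that add atoms: none
Why: Elimination and halogen–lithium exchange as in the second stage of a Corey–Fuchs alkyne synthesis: deprotonation at the oxygen-bearing vinyl carbon and loss of chloride give a chloroalkynyl ether, chlorine–lithium exchange gives acetylide 16, and protonation gives the ethynyl ether. The trimethylsilyl group keeps the other alkyne from being metalated.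

**Step 11**
Reactants: 17 (2S,3R)-1-(ethynyloxy)-2-[3-(3-methylbut-2-enyl)-4-(triisopropylsilyloxy)phenyl]-3-(triethylsilyloxy)-5-(trimethylsilyl)pent-4-yne
Product: 18 (2S,3R)-1-(ethynyloxy)-2-[3-(3-methylbut-2-enyl)-4-(triisopropylsilyloxy)phenyl]-3-(triethylsilyloxy)pent-4-yne
Conditions: K2CO3 (0.2 equiv), MeOH/THF, 0 °C → rt; Et3N-deactivated silica
Reagents that add atoms: none
Why: Methoxide-mediated protodesilylation of an alkynylsilane; the alkyl triethylsilyl ether, the hindered aryl triisopropylsilyl ether and the base-stable ethynyl ether should not be affected in the short reaction time. Acid is excluded in work-up because ynol ethers hydrate readily.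

**Step 12**
Reactants: 19 ethyl 4-methylpent-3-enoate
Product: 21 triisopropyl(5-methylhex-4-en-1-ynyloxy)silane, via lithium ynolate 20 (not isolated)
Conditions: CH2Br2, LiTMP, THF, −78 °C; 19; then LiHMDS, n-BuLi, −78 °C → rt; then TIPSCl, 0 °C
Reagents that add atoms: dibromomethane, BrCBr; chlorotriisopropylsilane, CC(C)[Si](Cl)(C(C)C)C(C)C
Why: Kowalski ester homologation stopped at the ynolate: addition of dibromomethyllithium to the ester, enolisation, bromine–lithium exchange and 1,2-shift of the alkyl group give ynolate 20. The bulky silyl chloride then silylates on oxygen and not on carbon, giving the siloxyalkyne.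

**Step 13**
Reactants: 18 (2S,3R)-1-(ethynyloxy)-2-[3-(3-methylbut-2-enyl)-4-(triisopropylsilyloxy)phenyl]-3-(triethylsilyloxy)pent-4-yne; 21 triisopropyl(5-methylhex-4-en-1-ynyloxy)silane
Product: 22 (3S,4R)-6-(3-methylbut-2-enyl)-3-[3-(3-methylbut-2-enyl)-4-(triisopropylsilyloxy)phenyl]-4-(triethylsilyloxy)-7-(triisopropylsilyloxy)-3,4-dihydro-2H-chromene (trans)
Conditions: [Rh(cod)2]BF4 (10 mol%), rac-BINAP (10 mol%), CH2Cl2, H2 then Ar purge; 21 (3 equiv); 18 added over 6 h, rt
Reagents that add atoms: none
Why: Proposed new method: a cationic monovalent rhodium bisphosphine complex should bind both alkynes of 18 and couple them oxidatively to a trivalent rhodacyclopentadiene, which forms C4a–C8a and closes ring C as the six-membered ring fused to the metallacycle. Coordination and insertion of 21, followed by C–C reductive elimination, then form C7–C8 and C5–C6 and close ring A, all six of whose carbons come from alkynes. The closest known reaction type is the cationic rhodium/bisphosphine-catalysed (2+2+2) cycloaddition of tethered 1,6- and 1,7-diynes with monoalkynes, together with rhodium-catalysed cyclotrimerisations that use aryl ethynyl ethers or ynamides as one component; a diyne whose tether starts at an ynol ether oxygen has not been combined with a siloxyalkyne. No stereocentre is formed, and C3 and C4 are spectators without an acidifying neighbour, so a racemic ligand is sufficient. The selectivity needed is regiochemical: C8 must bond to the oxygen-bearing carbon of 21 (future C7) and C5 to its prenyl-bearing carbon (future C6). This head-to-tail union is expected because the Rh–C8 carbon is the β-carbon of an enol ether and thus the nucleophilic terminus of the rhodacycle, whereas the oxygen-bearing carbon of 21 is its electrophilic, ketene-like carbon; the two CH termini C5 and C8 are sterically alike, so sterics should not override this bias. Cross-selectivity over homo-oligomerisation is to be secured by an excess of 21 and slow addition of 18, and room temperature avoids the retro-ene fragmentation of the alkyl ethynyl ether and the 1,3-silyl shift of 21.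

**Step 14**
Reactants: 22 (3S,4R)-6-(3-methylbut-2-enyl)-3-[3-(3-methylbut-2-enyl)-4-(triisopropylsilyloxy)phenyl]-4-(triethylsilyloxy)-7-(triisopropylsilyloxy)-3,4-dihydro-2H-chromene
Product: 23 (3S,4R)-6-(3-methylbut-2-enyl)-3-[3-(3-methylbut-2-enyl)-4-(triisopropylsilyloxy)phenyl]-7-(triisopropylsilyloxy)-3,4-dihydro-2H-chromen-4-ol
Conditions: AcOH/THF/H2O (3:1:1), rt
Reagents that add atoms: none
Why: Acid-catalysed hydrolysis of a silyl ether; an alkyl triethylsilyl ether is cleaved by dilute acetic acid far faster than aryl triisopropylsilyl ethers, whose oxygen is poorly basic and whose silicon is hindered. The medium is too weak to cyclise the prenyl groups, whose neighbouring phenols are still masked.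

**Step 15**
Reactants: 23 (3S,4R)-6-(3-methylbut-2-enyl)-3-[3-(3-methylbut-2-enyl)-4-(triisopropylsilyloxy)phenyl]-7-(triisopropylsilyloxy)-3,4-dihydro-2H-chromen-4-ol
Product: 24 (3S)-6-(3-methylbut-2-enyl)-3-[3-(3-methylbut-2-enyl)-4-(triisopropylsilyloxy)phenyl]-7-(triisopropylsilyloxy)-2,3-dihydro-4H-chromen-4-one
Conditions: Dess–Martin periodinane, pyridine, CH2Cl2, 0 °C → rt
Reagents that add atoms: none
Why: Dess–Martin oxidation of a secondary benzylic alcohol; the buffered, non-enolising medium leaves the trisubstituted alkenes and silyl ethers untouched and should carry the C3 configuration into the α-aryl ketone unchanged.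

**Step 16**
Reactants: 24 (3S)-6-(3-methylbut-2-enyl)-3-[3-(3-methylbut-2-enyl)-4-(triisopropylsilyloxy)phenyl]-7-(triisopropylsilyloxy)-2,3-dihydro-4H-chromen-4-one
Product: 25 (3S)-7-hydroxy-3-[4-hydroxy-3-(3-methylbut-2-enyl)phenyl]-6-(3-methylbut-2-enyl)-2,3-dihydro-4H-chromen-4-one
Conditions: TBAF, AcOH (1:1.2), THF, 0 °C
Reagents that add atoms: none
Why: Fluoride-induced cleavage of aryl silyl ethers, which is fast because phenoxides are good leaving groups; the excess of acetic acid keeps the medium from becoming basic, so that the α-aryl ketone is not enolised and the prenyl groups are not exposed to strong acid.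

## Compound list

1 | methyl 2-(3-bromo-4-hydroxyphenyl)acetate | COC(=O)Cc1ccc(O)c(Br)c1 | starting material
2 | methyl 2-[3-bromo-4-(triisopropylsilyloxy)phenyl]acetate | COC(=O)Cc1ccc(O[Si](C(C)C)(C(C)C)C(C)C)c(Br)c1 | intermediate
3 | tributyl(3-methylbut-2-enyl)stannane | CCCC[Sn](CCCC)(CCCC)CC=C(C)C | starting material
4 | methyl 2-[3-(3-methylbut-2-enyl)-4-(triisopropylsilyloxy)phenyl]acetate | COC(=O)Cc1ccc(O[Si](C(C)C)(C(C)C)C(C)C)c(CC=C(C)C)c1 | intermediate
5 | 2-[3-(3-methylbut-2-enyl)-4-(triisopropylsilyloxy)phenyl]acetic acid | OC(=O)Cc1ccc(O[Si](C(C)C)(C(C)C)C(C)C)c(CC=C(C)C)c1 | intermediate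
6 | (R)-4-benzyloxazolidin-2-one | O=C1N[C@H](Cc2ccccc2)CO1 | starting material
7 | mixed anhydride of 5 with pivalic acid (not isolated) | CC(C)(C)C(=O)OC(=O)Cc1ccc(O[Si](C(C)C)(C(C)C)C(C)C)c(CC=C(C)C)c1 | intermediate
8 | (4R)-4-benzyl-3-{2-[3-(3-methylbut-2-enyl)-4-(triisopropylsilyloxy)phenyl]acetyl}-1,3-oxazolidin-2-one | O=C(Cc1ccc(O[Si](C(C)C)(C(C)C)C(C)C)c(CC=C(C)C)c1)N1[C@H](Cc2ccccc2)COC1=O | intermediate
9 | 3-(trimethylsilyl)propynal | C[Si](C)(C)C#CC=O | starting material
10 | dibutylboron Z-enolate of 8 (not isolated) | CCCCB(CCCC)O/C(=C\c1ccc(O[Si](C(C)C)(C(C)C)C(C)C)c(CC=C(C)C)c1)N1[C@H](Cc2ccccc2)COC1=O | intermediate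
11 | (4R)-4-benzyl-3-{(2R,3R)-3-hydroxy-2-[3-(3-methylbut-2-enyl)-4-(triisopropylsilyloxy)phenyl]-5-(trimethylsilyl)pent-4-ynoyl}-1,3-oxazolidin-2-one | O=C([C@H](c1ccc(O[Si](C(C)C)(C(C)C)C(C)C)c(CC=C(C)C)c1)[C@@H](O)C#C[Si](C)(C)C)N1[C@H](Cc2ccccc2)COC1=O | intermediate
12 | (4R)-4-benzyl-3-{(2R,3R)-2-[3-(3-methylbut-2-enyl)-4-(triisopropylsilyloxy)phenyl]-3-(triethylsilyloxy)-5-(trimethylsilyl)pent-4-ynoyl}-1,3-oxazolidin-2-one | O=C([C@H](c1ccc(O[Si](C(C)C)(C(C)C)C(C)C)c(CC=C(C)C)c1)[C@@H](O[Si](CC)(CC)CC)C#C[Si](C)(C)C)N1[C@H](Cc2ccccc2)COC1=O | intermediate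
13 | (2S,3R)-2-[3-(3-methylbut-2-enyl)-4-(triisopropylsilyloxy)phenyl]-3-(triethylsilyloxy)-5-(trimethylsilyl)pent-4-yn-1-ol | OC[C@H](c1ccc(O[Si](C(C)C)(C(C)C)C(C)C)c(CC=C(C)C)c1)[C@@H](O[Si](CC)(CC)CC)C#C[Si](C)(C)C | intermediate
14 | (2S,3R)-2-[3-(3-methylbut-2-enyl)-4-(triisopropylsilyloxy)phenyl]-3-(triethylsilyloxy)-5-(trimethylsilyl)pent-4-ynyl formate | O=COC[C@H](c1ccc(O[Si](C(C)C)(C(C)C)C(C)C)c(CC=C(C)C)c1)[C@@H](O[Si](CC)(CC)CC)C#C[Si](C)(C)C | intermediate
15 | (2S,3R)-1-(2,2-dichloroethenyloxy)-2-[3-(3-methylbut-2-enyl)-4-(triisopropylsilyloxy)phenyl]-3-(triethylsilyloxy)-5-(trimethylsilyl)pent-4-yne | ClC(Cl)=COC[C@H](c1ccc(O[Si](C(C)C)(C(C)C)C(C)C)c(CC=C(C)C)c1)[C@@H](O[Si](CC)(CC)CC)C#C[Si](C)(C)C | intermediate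
16 | lithium acetylide of 17, lithiated at the ethynyl ether terminus (not isolated) | [Li]C#COC[C@H](c1ccc(O[Si](C(C)C)(C(C)C)C(C)C)c(CC=C(C)C)c1)[C@@H](O[Si](CC)(CC)CC)C#C[Si](C)(C)C | intermediate
17 | (2S,3R)-1-(ethynyloxy)-2-[3-(3-methylbut-2-enyl)-4-(triisopropylsilyloxy)phenyl]-3-(triethylsilyloxy)-5-(trimethylsilyl)pent-4-yne | C#COC[C@H](c1ccc(O[Si](C(C)C)(C(C)C)C(C)C)c(CC=C(C)C)c1)[C@@H](O[Si](CC)(CC)CC)C#C[Si](C)(C)C | intermediate
18 | (2S,3R)-1-(ethynyloxy)-2-[3-(3-methylbut-2-enyl)-4-(triisopropylsilyloxy)phenyl]-3-(triethylsilyloxy)pent-4-yne (syn diyne) | C#COC[C@H](c1ccc(O[Si](C(C)C)(C(C)C)C(C)C)c(CC=C(C)C)c1)[C@@H](O[Si](CC)(CC)CC)C#C | intermediate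
19 | ethyl 4-methylpent-3-enoate | CCOC(=O)CC=C(C)C | starting material
20 | lithium 5-methylhex-4-en-1-yn-1-olate (not isolated) | [Li+].[O-]C#CCC=C(C)C | intermediate
21 | triisopropyl(5-methylhex-4-en-1-ynyloxy)silane | CC(C)=CCC#CO[Si](C(C)C)(C(C)C)C(C)C | intermediate
22 | (3S,4R)-6-(3-methylbut-2-enyl)-3-[3-(3-methylbut-2-enyl)-4-(triisopropylsilyloxy)phenyl]-4-(triethylsilyloxy)-7-(triisopropylsilyloxy)-3,4-dihydro-2H-chromene | CC[Si](CC)(CC)O[C@H]1c2cc(CC=C(C)C)c(O[Si](C(C)C)(C(C)C)C(C)C)cc2OC[C@@H]1c1ccc(O[Si](C(C)C)(C(C)C)C(C)C)c(CC=C(C)C)c1 | intermediate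
23 | (3S,4R)-6-(3-methylbut-2-enyl)-3-[3-(3-methylbut-2-enyl)-4-(triisopropylsilyloxy)phenyl]-7-(triisopropylsilyloxy)-3,4-dihydro-2H-chromen-4-ol | O[C@H]1c2cc(CC=C(C)C)c(O[Si](C(C)C)(C(C)C)C(C)C)cc2OC[C@@H]1c1ccc(O[Si](C(C)C)(C(C)C)C(C)C)c(CC=C(C)C)c1 | intermediate
24 | (3S)-6-(3-methylbut-2-enyl)-3-[3-(3-methylbut-2-enyl)-4-(triisopropylsilyloxy)phenyl]-7-(triisopropylsilyloxy)-2,3-dihydro-4H-chromen-4-one | O=C1c2cc(CC=C(C)C)c(O[Si](C(C)C)(C(C)C)C(C)C)cc2OC[C@@H]1c1ccc(O[Si](C(C)C)(C(C)C)C(C)C)c(CC=C(C)C)c1 | intermediate
25 | (3S)-7-hydroxy-3-[4-hydroxy-3-(3-methylbut-2-enyl)phenyl]-6-(3-methylbut-2-enyl)-2,3-dihydro-4H-chromen-4-one | CC(C)=CCc1cc([C@H]2COc3cc(O)c(CC=C(C)C)cc3C2=O)ccc1O | target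

## Step count and least certain steps

Total step count: 16. Longest linear sequence: 15 steps (1 to 25 through steps 1–11 and 13–16); step 12 is a one-step branch.

**Step 13 (key step).**
- What may go wrong: insertion of 21 in the reverse orientation, which would exchange the oxygen and prenyl positions on ring A. Oxidative coupling of a 1,7-diyne is also slower than that of a 1,6-diyne, which leaves room for homo-oligomerisation of the terminal alkynes or of 21. Either ynol ether may also decompose under Lewis acid.
- Fallback by known chemistry, setting out from 8 and returning at 22, with ring A brought in as a preformed arene: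
  - 2-Bromo-4-hydroxybenzaldehyde F1 is iodinated at the unhindered position ortho to the hydroxyl (NIS, MeCN) to 2-bromo-4-hydroxy-5-iodobenzaldehyde F2.
  - F2 is silylated (TIPSCl, imidazole) to 2-bromo-5-iodo-4-(triisopropylsilyloxy)benzaldehyde F3.
  - F3 is coupled at the iodide only with 3 (Pd2(dba)3, AsPh3, DMF, 50 °C) to 2-bromo-5-(3-methylbut-2-enyl)-4-(triisopropylsilyloxy)benzaldehyde F4.
  - Enolate 10, made from 8 as in step 5, adds to F4 in the same syn sense to give the aldol adduct F5.
  - Silylation (TESOTf, 2,6-lutidine) gives the triethylsilyl ether F6, and LiBH4 gives the bromo alcohol F7.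
  - Intramolecular palladium-catalysed C–O coupling of the primary alcohol with the aryl bromide (Pd(OAc)2, 2-(di-tert-butylphosphino)-1,1'-binaphthyl, Cs2CO3, toluene, 80 °C) closes ring C at O1–C8a and gives 22.
- This gives up the convergence and the short route, but each operation has a close counterpart in known chemistry.

**Step 9.**
- What may go wrong: attack of the chlorophosphonium by-product on the triethylsilyl ether (loss of the group or its exchange for chloride), and sluggish olefination of the hindered formate.
- Fallback from 13, returning at 17: deprotonation with KH in THF in the presence of trichloroethylene (−50 °C → rt) gives the (E)-1,2-dichlorovinyl ether F8. The n-BuLi treatment of step 10 converts F8 through 16 into 17.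
- The weak point of this fallback is 1,5-migration of the triethylsilyl group in the potassium alkoxide. It is to be limited by generating the alkoxide cold and with the electrophile already present.

**Step 2.**
- What may go wrong: transfer of the prenyl group through its tertiary terminus, and slow oxidative addition at the hindered, electron-rich C–Br bond.
- Fallback from 2, returning at 4, with reversed polarity: Miyaura borylation (B2pin2, PdCl2(dppf), KOAc, dioxane, 85 °C) gives the aryl boronate F9. Suzuki–Miyaura coupling with 1-bromo-3-methylbut-2-ene F10 (Pd(PPh3)4, K3PO4, THF/H2O, 50 °C) then gives 4.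
- Here the prenyl unit enters as the π-allyl electrophile, so no allyl-transposing transmetalation can occur.

**Step 12.**
- What may go wrong: α-deprotonation of the β,γ-unsaturated ester in competition with carbenoid addition, with migration of the double bond into conjugation, and silylation of the ynolate on carbon.
- Fallback: it does not set out from 19 but from commercial 1-bromo-3-methylbut-2-ene F10, and it returns at 20 and hence at 21. CuCl-catalysed coupling with ethynylmagnesium bromide in THF gives 5-methylhex-4-en-1-yne F11. Its lithium acetylide (n-BuLi, THF, −78 °C) is oxidised with lithium tert-butyl peroxide (from t-BuOOH and LiHMDS) to ynolate 20, which is silylated with TIPSCl as in step 12.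

**Step 16 (with step 15).**
- What may go wrong: enolisation of the α-aryl ketone during desilylation, eroding the C3 configuration.
- Fallback from 23, returning at 25: the two aryl silyl groups are removed first, while no enolisable centre exists (TBAF, THF, 0 °C), to give the triol F12. Its benzylic alcohol, activated by the para hydroxyl O7, is then oxidised under neutral conditions with activated MnO2 (EtOAc, rt) to 25.

## Further compounds

F1 | step 13 | 2-bromo-4-hydroxybenzaldehyde (commercial) | O=Cc1ccc(O)cc1Br
F2 | step 13 | 2-bromo-4-hydroxy-5-iodobenzaldehyde | O=Cc1cc(I)c(O)cc1Br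
F3 | step 13 | 2-bromo-5-iodo-4-(triisopropylsilyloxy)benzaldehyde | O=Cc1cc(I)c(O[Si](C(C)C)(C(C)C)C(C)C)cc1Br
F4 | step 13 | 2-bromo-5-(3-methylbut-2-enyl)-4-(triisopropylsilyloxy)benzaldehyde | O=Cc1cc(CC=C(C)C)c(O[Si](C(C)C)(C(C)C)C(C)C)cc1Br
F5 | step 13 | (4R)-4-benzyl-3-{(2R,3R)-3-[2-bromo-5-(3-methylbut-2-enyl)-4-(triisopropylsilyloxy)phenyl]-3-hydroxy-2-[3-(3-methylbut-2-enyl)-4-(triisopropylsilyloxy)phenyl]propanoyl}-1,3-oxazolidin-2-one | O=C([C@H](c1ccc(O[Si](C(C)C)(C(C)C)C(C)C)c(CC=C(C)C)c1)[C@@H](O)c1cc(CC=C(C)C)c(O[Si](C(C)C)(C(C)C)C(C)C)cc1Br)N1[C@H](Cc2ccccc2)COC1=O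
F6 | step 13 | (4R)-4-benzyl-3-{(2R,3R)-3-[2-bromo-5-(3-methylbut-2-enyl)-4-(triisopropylsilyloxy)phenyl]-2-[3-(3-methylbut-2-enyl)-4-(triisopropylsilyloxy)phenyl]-3-(triethylsilyloxy)propanoyl}-1,3-oxazolidin-2-one | O=C([C@H](c1ccc(O[Si](C(C)C)(C(C)C)C(C)C)c(CC=C(C)C)c1)[C@@H](O[Si](CC)(CC)CC)c1cc(CC=C(C)C)c(O[Si](C(C)C)(C(C)C)C(C)C)cc1Br)N1[C@H](Cc2ccccc2)COC1=O
F7 | step 13 | (2S,3R)-3-[2-bromo-5-(3-methylbut-2-enyl)-4-(triisopropylsilyloxy)phenyl]-2-[3-(3-methylbut-2-enyl)-4-(triisopropylsilyloxy)phenyl]-3-(triethylsilyloxy)propan-1-ol | OC[C@H](c1ccc(O[Si](C(C)C)(C(C)C)C(C)C)c(CC=C(C)C)c1)[C@@H](O[Si](CC)(CC)CC)c1cc(CC=C(C)C)c(O[Si](C(C)C)(C(C)C)C(C)C)cc1Br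
F8 | step 9 | (2S,3R)-1-[(E)-1,2-dichloroethenyloxy]-2-[3-(3-methylbut-2-enyl)-4-(triisopropylsilyloxy)phenyl]-3-(triethylsilyloxy)-5-(trimethylsilyl)pent-4-yne | Cl/C=C(/Cl)OC[C@H](c1ccc(O[Si](C(C)C)(C(C)C)C(C)C)c(CC=C(C)C)c1)[C@@H](O[Si](CC)(CC)CC)C#C[Si](C)(C)C
F9 | step 2 | methyl 2-[3-(4,4,5,5-tetramethyl-1,3,2-dioxaborolan-2-yl)-4-(triisopropylsilyloxy)phenyl]acetate | COC(=O)Cc1ccc(O[Si](C(C)C)(C(C)C)C(C)C)c(B2OC(C)(C)C(C)(C)O2)c1
F10 | step 2 | 1-bromo-3-methylbut-2-ene (commercial; also the starting point of the fallback to step 12) | CC(C)=CCBr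
F11 | step 12 | 5-methylhex-4-en-1-yne | C#CCC=C(C)C
F12 | step 16 | (3S,4R)-3-[4-hydroxy-3-(3-methylbut-2-enyl)phenyl]-6-(3-methylbut-2-enyl)-3,4-dihydro-2H-chromene-4,7-diol | O[C@H]1c2cc(CC=C(C)C)c(O)cc2OC[C@@H]1c1ccc(O)c(CC=C(C)C)c1
A1 | alternative 1 | 5-methoxy-2-(3-methylbut-2-enyl)phenol | COc1ccc(CC=C(C)C)c(O)c1
A2 | alternative 1 | (E)-1-diazo-7-methylocta-3,6-dien-2-one | [N-]=[N+]=CC(=O)/C=C/CC=C(C)C
A3 | alternative 1 | methoxyethyne | COC#C
A4 | alternative 2 | (3S)-3-[4-hydroxy-3-(3-methylbut-2-enyl)phenyl]-6-(3-methylbut-2-enyl)-7-(triisopropylsilyloxy)-2,3-dihydro-4H-chromen-4-one | O=C1c2cc(CC=C(C)C)c(O[Si](C(C)C)(C(C)C)C(C)C)cc2OC[C@@H]1c1ccc(O)c(CC=C(C)C)c1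
A5 | alternative 2 | 2-{2-acetoxy-2-[4-hydroxy-3-(3-methylbut-2-enyl)phenyl]ethoxy}-5-(3-methylbut-2-enyl)-4-(triisopropylsilyloxy)benzaldehyde (racemic at the acetoxy carbon, which becomes trigonal) | CC(=O)OC(COc1cc(O[Si](C(C)C)(C(C)C)C(C)C)c(CC=C(C)C)cc1C=O)c1ccc(O)c(CC=C(C)C)c1
A6 | alternative 3 | (3S,4S)-7-(tert-butyldimethylsilyloxy)-3-[4-hydroxy-3-(3-methylbut-2-enyl)phenyl]-6-(3-methylbut-2-enyl)-4-(triethylsilyloxy)-3,4-dihydro-2H-chromene (cis) | CC[Si](CC)(CC)O[C@@H]1c2cc(CC=C(C)C)c(O[Si](C)(C)C(C)(C)C)cc2OC[C@@H]1c1ccc(O)c(CC=C(C)C)c1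
A7 | alternative 3 | 7-methyloct-6-en-1-yn-3-one | C#CC(=O)CCC=C(C)C
A8 | alternative 3 | 2-[(3S,4S)-7-(tert-butyldimethylsilyloxy)-6-(3-methylbut-2-enyl)-4-(triethylsilyloxy)-3,4-dihydro-2H-chromen-3-yl]acetaldehyde | CC[Si](CC)(CC)O[C@@H]1c2cc(CC=C(C)C)c(O[Si](C)(C)C(C)(C)C)cc2OC[C@@H]1CC=O
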